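**Retrosynthetic overview** (ring atoms O1, O2, C3–C6; open-chain precursors keep the same C1–C16 numbering, so C3 = ketone, C6 = peroxide carbon, C8 = side-chain stereocentre)

1. The 1,2-dioxane is the only ring and is formed last: the C6–O1 bond is made by adding the O–OH of the C3 perhydrate of an unsaturated β-keto ester across its own 1,1-disubstituted alkene. This sets C6; C3 settles as the stable hemiketal anomer.
2. The β-keto ester comes from a crossed Claisen condensation of methyl acetate with an α-methyl ester (C2–C3 bond).
3. That ester comes from a Negishi coupling (C5–C6 bond) of a Roche-ester-derived alkylzinc, which supplies C4, with a 2-alkenyl triflate.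
4. The alkenyl triflate comes from a methyl ketone made by copper-catalysed asymmetric conjugate addition of (8-phenyloctyl)magnesium bromide to (E)-pent-3-en-2-one (sets C8).

Assumption: each chiral ligand or catalyst is used as the enantiomer (both are available) that gives the configuration stated; where the sense of induction cannot be known beforehand it is fixed by a test run with each enantiomer.

**Step 1**
Reactants: 1 (8-bromooctyl)benzene; 2 (E)-pent-3-en-2-one
Product: 4 (R)-4-methyl-12-phenyldodecan-2-one, via (8-phenyloctyl)magnesium bromide 3 (not isolated)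
Conditions: 1, Mg, Et2O, reflux; then added slowly to 2, CuBr·SMe2 (5 mol %), Josiphos ligand [(R)-1-[(S)-2-(diphenylphosphino)ferrocenyl]ethyldicyclohexylphosphine or its mirror image, 6 mol %], t-BuOMe, −75 °C; 1 M HCl
Reagents that add atoms: none
Why: Copper-catalysed asymmetric conjugate addition of a Grignard reagent to an acyclic enone, in which the chiral diphosphine–copper complex delivers the alkyl group to one face of the β-carbon and so sets the side-chain methyl stereocentre (C8) as R.

**Step 2**
Reactants: 4 (R)-4-methyl-12-phenyldodecan-2-one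
Product: 6 (R)-4-methyl-12-phenyldodec-1-en-2-yl trifluoromethanesulfonate, via lithium (R)-4-methyl-12-phenyldodec-1-en-2-olate 5 (not isolated)
Conditions: LDA (commercial solution, 1.1 equiv), THF, −78 °C; Comins' reagent, −78 → 0 °C; 1 M HCl
Reagents that add atoms: Comins' reagent, N-(5-chloropyridin-2-yl)-1,1,1-trifluoro-N-(trifluoromethylsulfonyl)methanesulfonamide, Clc1ccc(nc1)N(S(=O)(=O)C(F)(F)F)S(=O)(=O)C(F)(F)F
Why: Kinetic enolisation at the unhindered methyl group followed by O-triflation gives the terminal enol triflate; the stereocentre is β to the carbonyl and is not touched.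

**Step 3**
Reactants: 6 (R)-4-methyl-12-phenyldodec-1-en-2-yl trifluoromethanesulfonate; 7 methyl (S)-3-bromo-2-methylpropanoate
Product: 9 methyl (2R,6R)-2,6-dimethyl-4-methylidene-14-phenyltetradecanoate, via [(S)-3-methoxy-2-methyl-3-oxopropyl]zinc bromide 8 (not isolated)
Conditions: 7 (1.3 equiv), Zn dust, I2 (5 mol %), DMA, 70 °C; then 6, PdCl2(dppf) (dppf = 1,1'-bis(diphenylphosphino)ferrocene, 3 mol %), THF, 45 °C
Reagents that add atoms: none
Why: Zinc insertion into the primary C–Br bond gives an ester-tolerant alkylzinc whose stereocentre is not the metallated carbon, and Negishi cross-coupling with the alkenyl triflate forms C5–C6 and carries the chiral-pool centre in unchanged as C4 (R).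

**Step 4**
Reactants: 9 methyl (2R,6R)-2,6-dimethyl-4-methylidene-14-phenyltetradecanoate
Product: 10 methyl (4R,8R)-4,8-dimethyl-6-methylidene-3-oxo-16-phenylhexadecanoate
Conditions: MeOAc (4.2 equiv), LDA (commercial solution, 4.0 equiv), THF, −78 °C; then 9, −78 → −30 °C; 1 M HCl
Reagents that add atoms: methyl acetate, COC(C)=O
Why: Crossed Claisen condensation in which the lithium enolate of methyl acetate acylates on the methyl ester; the product is held as its C2 enolate and no free amide base is present, so the C4 centre is not epimerised.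

**Step 5**
Reactants: 10 methyl (4R,8R)-4,8-dimethyl-6-methylidene-3-oxo-16-phenylhexadecanoate
Product: 12 methyl 2-[(3S,4R,6S)-3-hydroxy-4,6-dimethyl-6-[(2R)-2-methyl-10-phenyldecyl]-1,2-dioxan-3-yl]acetate, via C3 perhydrate 11 (not isolated)
Conditions: H2O2 (anhydrous, in Et2O, 1.5 equiv), chiral IDPi acid (confined imidodiphosphorimidate built from two 3,3'-diaryl-1,1'-bi-2-naphthol units with N-triflyl groups, 5 mol %), MgSO4, cyclohexane/CHCl3, 0 → 25 °C
Reagents that add atoms: hydrogen peroxide, OO
Why: Proposed new method: the ketone and H2O2 equilibrate under acid catalysis with perhydrate 11; inside the confined chiral anion the acid protonates the CH2 terminus of the alkene while the distal, α-effect oxygen of the O–OH group attacks the developing tertiary centre C6 in a 6-exo, concerted-asynchronous Markovnikov addition (the catalyst's basic oxygen takes the OOH proton), so the C6–O1 bond, the ring and the C6 configuration are set in one event; a chair transition state with the C4 methyl and the long C6 substituent equatorial, reinforced by the matched catalyst enantiomer, gives 6S, and C3 settles by ring–chain equilibration as the axial-OH anomer (3S); the closest known reactions are the IDPi-catalysed asymmetric intramolecular hydroalkoxylation of 1,1-disubstituted alkenols to 2,2-disubstituted tetrahydrofurans and the acid-catalysed Markovnikov addition of H2O2 and hydroperoxides to isobutene-type alkenes.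

**Compound list**

1 | (8-bromooctyl)benzene | BrCCCCCCCCc1ccccc1 | starting material
2 | (E)-pent-3-en-2-one | C/C=C/C(C)=O | starting material
3 | (8-phenyloctyl)magnesium bromide | Br[Mg]CCCCCCCCc1ccccc1 | intermediate
4 | (R)-4-methyl-12-phenyldodecan-2-one | CC(=O)C[C@H](C)CCCCCCCCc1ccccc1 | intermediate
5 | lithium (R)-4-methyl-12-phenyldodec-1-en-2-olate | [Li]OC(=C)C[C@H](C)CCCCCCCCc1ccccc1 | intermediate
6 | (R)-4-methyl-12-phenyldodec-1-en-2-yl trifluoromethanesulfonate | C=C(OS(=O)(=O)C(F)(F)F)C[C@H](C)CCCCCCCCc1ccccc1 | intermediate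
7 | methyl (S)-3-bromo-2-methylpropanoate | COC(=O)[C@H](C)CBr | starting material
8 | [(S)-3-methoxy-2-methyl-3-oxopropyl]zinc bromide | COC(=O)[C@H](C)C[Zn]Br | intermediate
9 | methyl (2R,6R)-2,6-dimethyl-4-methylidene-14-phenyltetradecanoate | COC(=O)[C@H](C)CC(=C)C[C@H](C)CCCCCCCCc1ccccc1 | intermediate
10 | methyl (4R,8R)-4,8-dimethyl-6-methylidene-3-oxo-16-phenylhexadecanoate | COC(=O)CC(=O)[C@H](C)CC(=C)C[C@H](C)CCCCCCCCc1ccccc1 | intermediate
11 | methyl (4R,8R)-3-hydroperoxy-3-hydroxy-4,8-dimethyl-6-methylidene-16-phenylhexadecanoate (both C3 epimers) | COC(=O)CC(O)(OO)[C@H](C)CC(=C)C[C@H](C)CCCCCCCCc1ccccc1 | intermediate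
12 | methyl 2-[(3S,4R,6S)-3-hydroxy-4,6-dimethyl-6-[(2R)-2-methyl-10-phenyldecyl]-1,2-dioxan-3-yl]acetate | COC(=O)C[C@]1(O)OO[C@@](C)(C[C@H](C)CCCCCCCCc2ccccc2)C[C@H]1C | target

**Total step count:** 5. **Longest linear sequence:** 5 steps (1 → 4 → 6 → 9 → 10 → 12).

**Three steps most likely to fail**

Step 5 (the proposed new step) is the most likely to fail. H2O2 and ether may level the acid so that the alkene is not activated. The ketone, enol or hemiketal OH oxygen may close 5-exo to a tetrahydrofuran instead of the O–OH oxygen closing 6-exo. The alkene may migrate into conjugation with loss of C4, excess H2O2 may exchange the hemiketal OH, and untethered addition or a weak catalyst bias would give the C6 epimer. The fallback uses known chemistry, sets out from 10 and comes back at 12. Isayama–Mukaiyama hydroperoxysilylation of 10 (O2 at 1 atm, Et3SiH, cobalt bis(2,2,6,6-tetramethylheptane-3,5-dionate), Co(thd)2, 10 mol %, 1,2-dichloroethane, 25 °C) forms the C6–O bond by hydrogen-atom transfer and O2 capture. It gives methyl (4R,8R)-4,6,8-trimethyl-3-oxo-16-phenyl-6-[(triethylsilyl)peroxy]hexadecanoate F1 as both C6 epimers. HF·pyridine in THF at 0 °C removes the silyl group and the free hydroperoxide closes onto the C3 ketone. This gives 12 together with its C6 epimer, methyl 2-[(3S,4R,6R)-3-hydroxy-4,6-dimethyl-6-[(2R)-2-methyl-10-phenyldecyl]-1,2-dioxan-3-yl]acetate F2, which is removed by chromatography (HPLC if needed). Control at C6 is given up (about 1:1 expected).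

Step 1 may give insufficient enantiomeric excess, because the enone carries only a small β-methyl group and the Grignard is a long primary alkyl; 1,2-addition is a second risk. The minor enantiomer of 4 ends up as a remote C8 diastereomer of 12 that is very hard to separate. The fallback sets out from 3 and comes back at 4. Grignard 3 is added to methyl (E)-but-2-enoate with CuI and 2,2'-bis(di-p-tolylphosphino)-1,1'-binaphthyl (t-BuOMe, −40 °C), the well-documented pairing of a long-chain Grignard with a crotonate, to give methyl (R)-3-methyl-11-phenylundecanoate F3. MeNH(OMe)·HCl and i-PrMgCl (THF, −20 °C) convert it to (R)-N-methoxy-N,3-dimethyl-11-phenylundecanamide F4. MeMgBr (THF, 0 °C) then gives 4.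

Step 4 may suffer from self-condensation of methyl acetate, slow attack on the α-branched ester, or partial epimerisation at C4. The fallback sets out from 9 and comes back at 10. LiOH (THF/MeOH/H2O, 25 °C) gives (2R,6R)-2,6-dimethyl-4-methylidene-14-phenyltetradecanoic acid F5. 1,1'-Carbonyldiimidazole in THF converts it to (2R,6R)-1-(1H-imidazol-1-yl)-2,6-dimethyl-4-methylidene-14-phenyltetradecan-1-one F6, used without isolation. Mg(O2CCH2CO2Me)2 (from potassium methyl malonate and MgCl2, THF, 25 → 40 °C) C-acylates under near-neutral conditions and, after decarboxylation on mild acidic work-up, gives 10.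

**Further compounds**

F1 | step 5 | methyl (4R,8R)-4,6,8-trimethyl-3-oxo-16-phenyl-6-[(triethylsilyl)peroxy]hexadecanoate (both C6 epimers) | COC(=O)CC(=O)[C@H](C)CC(C)(OO[Si](CC)(CC)CC)C[C@H](C)CCCCCCCCc1ccccc1
F2 | step 5 | methyl 2-[(3S,4R,6R)-3-hydroxy-4,6-dimethyl-6-[(2R)-2-methyl-10-phenyldecyl]-1,2-dioxan-3-yl]acetate | COC(=O)C[C@]1(O)OO[C@](C)(C[C@H](C)CCCCCCCCc2ccccc2)C[C@H]1C
F3 | step 1 | methyl (R)-3-methyl-11-phenylundecanoate | COC(=O)C[C@H](C)CCCCCCCCc1ccccc1
F4 | step 1 | (R)-N-methoxy-N,3-dimethyl-11-phenylundecanamide | CON(C)C(=O)C[C@H](C)CCCCCCCCc1ccccc1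
F5 | step 4 | (2R,6R)-2,6-dimethyl-4-methylidene-14-phenyltetradecanoic acid | OC(=O)[C@H](C)CC(=C)C[C@H](C)CCCCCCCCc1ccccc1
F6 | step 4 | (2R,6R)-1-(1H-imidazol-1-yl)-2,6-dimethyl-4-methylidene-14-phenyltetradecan-1-one | O=C(n1ccnc1)[C@H](C)CC(=C)C[C@H](C)CCCCCCCCc1ccccc1
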